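**Strategy.** Everything rests on cutting the C3–C4 bond of the ten-membered carbocycle (germacrane numbering). It is the only ring bond that links two planar carbons, C3 of the furanone ring and C4 of the Z-configured C4=C5 alkene, and it has no stereocentre beside it. A palladium-catalysed, copper-assisted thioether–stannane coupling makes this bond and closes the carbocycle in one operation, so the strained oxygen-bridged dienone appears last and C6, C7, C8 and C10 are never at risk. The precursor is an open chain that already carries the 5-methylsulfanyl-3(2H)-furanone, the trans α-methylene-γ-lactone, the C8 silyl ether and a Z-vinylstannane at C4.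

Key step: step 19

Remark on numbering: C1–C15 are germacrane locants; the descriptors at C6 and C7 change along the route only because substituent priorities change, while the spatial arrangement stays that of the target (6S,7S,8R,10R).

Remark on the chemistry: C5–C7 are brought in as a ring-locked 3-(bromomethyl)butenolide, because the 6,7-trans/7,8-anti triad of the target is what chair-type addition of an E-configured allyl metal gives, whereas an open-chain (Z)-2-(bromomethyl)enoate would be expected to give the 7,8-syn isomer; tert-butyl acrylate serves the side-chain branch so that the acid can be freed without touching the acetate.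

**Fragment A: furanone aldehyde (C1–C3, C8–C10, C14)**

Step 1
Reactants: 1 L-lactic acid
Product: 2 (2S,5S)-2-tert-butyl-5-methyl-1,3-dioxolan-4-one
Conditions: t-BuCHO, TsOH·H2O (cat.), H2SO4 (cat.), pentane, reflux, Dean–Stark; crystallisation from pentane/Et2O, −78 °C
Reagents that add atoms: pivalaldehyde, CC(C)(C)C=O
Why: Acid-catalysed acetalisation under thermodynamic control should favour the cis dioxolanone, whose new acetal centre (2S) is set by the lactic acid centre, and low-temperature crystallisation should remove the minor trans isomer.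

Step 2
Reactants: 2 (2S,5S)-2-tert-butyl-5-methyl-1,3-dioxolan-4-one
Product: 3 (2S,5R)-2-tert-butyl-5-methyl-5-(prop-2-en-1-yl)-1,3-dioxolan-4-one
Conditions: LiN(i-Pr)2, THF, −78 °C; allyl bromide, −78 to −30 °C
Reagents that add atoms: allyl bromide, C=CCBr
Why: Enolate alkylation with self-regeneration of the stereocentre, in which the tert-butyl group shields one face of the planar lithium enolate so that the allyl group should enter trans to it and the quaternary centre (later C10) forms with overall retention.

Step 3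
Reactants: 3 (2S,5R)-2-tert-butyl-5-methyl-5-(prop-2-en-1-yl)-1,3-dioxolan-4-one
Product: 4 (2R)-2-hydroxy-N-methoxy-N,2-dimethylpent-4-enamide
Conditions: MeNH(OMe)·HCl, i-PrMgCl, THF, −20 to 0 °C
Reagents that add atoms: N,O-dimethylhydroxylamine hydrochloride, CNOC.Cl
Why: Weinreb aminolysis of the activated acylal-type lactone by the magnesium amide opens the dioxolanone, the hemiacetal alkoxide then loses pivalaldehyde, and the quaternary centre is not involved.

Step 4
Reactants: 4 (2R)-2-hydroxy-N-methoxy-N,2-dimethylpent-4-enamide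
Product: 5 (3R)-3-hydroxy-3-methylhex-5-en-2-one
Conditions: MeMgBr (3 equiv), THF, 0 °C; aq. NH4Cl
Reagents that add atoms: methylmagnesium bromide, C[Mg]Br
Why: Weinreb ketone synthesis, in which the chelated tetrahedral adduct should survive until work-up so that exactly one methyl group (C2) is added after the hydroxyl group has been deprotonated.

Step 5
Reactants: 5 (3R)-3-hydroxy-3-methylhex-5-en-2-one
Product: 6 (3R)-3-methyl-3-[(trimethylsilyl)oxy]hex-5-en-2-one
Conditions: Me3SiCl, imidazole, DMF, rt
Reagents that add atoms: chlorotrimethylsilane, C[Si](C)(C)Cl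
Why: Silylation masks the tertiary hydroxyl group, which would otherwise be drawn into xanthate formation with CS2 in the next step.

Step 6
Reactants: 6 (3R)-3-methyl-3-[(trimethylsilyl)oxy]hex-5-en-2-one
Product: 7 (4R)-4-methyl-1,1-bis(methylsulfanyl)-4-[(trimethylsilyl)oxy]hepta-1,6-dien-3-one
Conditions: LiN(SiMe3)2 (2.2 equiv), THF, −78 °C; CS2; MeI (2.5 equiv), −78 °C to rt
Reagents that add atoms: carbon disulfide, S=C=S; iodomethane, CI
Why: Formation of an α-oxo ketene dithioacetal, in which the enolate of the methyl ketone (the only enolisable position) adds to CS2 and the dithiocarboxylate is deprotonated again and S-methylated twice, which brings in C3 at the carboxyl oxidation level.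

Step 7
Reactants: 7 (4R)-4-methyl-1,1-bis(methylsulfanyl)-4-[(trimethylsilyl)oxy]hepta-1,6-dien-3-one
Product: 9 (2R)-2-methyl-5-(methylsulfanyl)-2-(prop-2-en-1-yl)furan-3(2H)-one, via hydroxy dithioacetal 8 (not isolated)
Conditions: CF3CO2H, CH2Cl2/H2O (20:1), 0 °C to rt
Reagents that add atoms: none
Why: Acid removes the trimethylsilyl group and protonates the push–pull enone at oxygen, so that the tertiary hydroxyl group should add to the bis(methylsulfanyl) carbon and methanethiol is lost (addition–elimination cyclisation to a 5-methylsulfanyl-3(2H)-furanone).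

Step 8
Reactants: 9 (2R)-2-methyl-5-(methylsulfanyl)-2-(prop-2-en-1-yl)furan-3(2H)-one
Product: 11 2-[(2R)-2-methyl-5-(methylsulfanyl)-3-oxo-2,3-dihydrofuran-2-yl]acetaldehyde, via diol 10 (not isolated)
Conditions: K2OsO4·2H2O (2 mol%), NMO, acetone/H2O, 0 °C; then NaIO4, rt
Reagents that add atoms: N-methylmorpholine N-oxide, C[N+]1([O-])CCOCC1; water, O
Why: Two-stage Lemieux–Johnson-type cleavage, in which the monosubstituted alkene should be dihydroxylated well ahead of the hindered conjugated furanone alkene and the deactivated vinylogous thioester sulfur, and periodate then gives the C8 aldehyde under near-neutral conditions that avoid β-elimination of the ring oxygen.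

**Fragment B: bromolactone (C5–C7, C11–C13)**

Step 9
Reactants: 12 (S)-glyceraldehyde acetonide, 13 methyl acrylate
Product: 14 methyl 2-{[(4S)-2,2-dimethyl-1,3-dioxolan-4-yl](hydroxy)methyl}prop-2-enoate (carbinol epimers)
Conditions: DABCO (0.5 equiv), neat 13 (4 equiv), rt, several days
Reagents that add atoms: none
Why: Morita–Baylis–Hillman reaction, in which the new carbinol centre may form as an epimer mixture because it becomes sp2 in step 12, while the dioxolane centre (later C6) should be kept in the weakly basic medium.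

Step 10
Reactants: 14 methyl 2-{[(4S)-2,2-dimethyl-1,3-dioxolan-4-yl](hydroxy)methyl}prop-2-enoate
Product: 16 (5S)-4-hydroxy-5-(hydroxymethyl)-3-methylideneoxolan-2-one, via triol ester 15 (not isolated)
Conditions: aq. HCl (1 M), THF, rt; then TsOH·H2O (cat.), toluene, 40 °C, removal of MeOH
Reagents that add atoms: none
Why: Acid hydrolysis of the acetonide frees the triol, and the secondary γ-hydroxyl group should lactonise onto the ester because the five-membered lactone is favoured over the six-membered one.

Step 11
Reactants: 16 (5S)-4-hydroxy-5-(hydroxymethyl)-3-methylideneoxolan-2-one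
Product: 17 (5S)-4-hydroxy-3-methylidene-5-{[(triethylsilyl)oxy]methyl}oxolan-2-one
Conditions: Et3SiCl (1.05 equiv), imidazole, CH2Cl2, −40 °C
Reagents that add atoms: chlorotriethylsilane, CC[Si](Cl)(CC)CC
Why: Selective silylation, in which the primary hydroxyl group should react well ahead of the hindered secondary allylic one at low temperature.

Step 12
Reactants: 17 (5S)-4-hydroxy-3-methylidene-5-{[(triethylsilyl)oxy]methyl}oxolan-2-one
Product: 18 (5R)-3-(bromomethyl)-5-{[(triethylsilyl)oxy]methyl}furan-2(5H)-one
Conditions: NBS, Me2S, CH2Cl2, −20 to 0 °C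
Reagents that add atoms: N-bromosuccinimide, O=C1CCC(=O)N1Br
Why: Corey–Kim-type activation of the allylic alcohol as an alkoxysulfonium salt and SN2' attack of bromide at the exocyclic methylene should give the conjugated bromomethyl butenolide from both carbinol epimers under neutral conditions that leave the C6 centre and the silyl ether intact.

**Union and elaboration to the precursor**

Step 13
Reactants: 11 2-[(2R)-2-methyl-5-(methylsulfanyl)-3-oxo-2,3-dihydrofuran-2-yl]acetaldehyde, 18 (5R)-3-(bromomethyl)-5-{[(triethylsilyl)oxy]methyl}furan-2(5H)-one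
Product: 19 Barbier adduct with free C8 hydroxyl (6R,7S,8R,10R)
Conditions: In powder (2 equiv), 18 (1.5 equiv), THF/H2O (3:1), rt
Reagents that add atoms: none
Why: Indium Barbier allylation through a chair Zimmerman–Traxler transition state, in which the allylindium from 18 should attack through its ring carbon (later C7) on the face away from the C6 substituent, which sets C7 trans to C6, and its ring-locked E geometry places C6 and the aldehyde chain both equatorial, which sets C8 (R) anti to C7.

Step 14
Reactants: 19 Barbier adduct (6R,7S,8R,10R)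
Product: 20 C5,C8-bis(triethylsilyl) ether (6R,7R,8R,10R)
Conditions: Et3SiOTf (1.5 equiv), 2,6-lutidine, CH2Cl2, −78 °C
Reagents that add atoms: triethylsilyl trifluoromethanesulfonate, CC[Si](CC)(CC)OS(=O)(=O)C(F)(F)F
Why: Silylation with the reactive silyl triflate should cap the hindered C8 hydroxyl group (and restore any primary silyl ether lost in step 13) before basic reagents are used, which blocks translactonisation to C8.

Step 15
Reactants: 20 C5,C8-bis(triethylsilyl) ether
Product: 21 C5 primary alcohol with C8 triethylsilyl ether (6R,7R,8R,10R)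
Conditions: HF·pyridine, pyridine, THF, 0 °C
Reagents that add atoms: none
Why: Selective desilylation, in which the unhindered primary silyl ether at C5 should be cleaved well before the secondary one at C8, which is flanked by C7 and the neopentyl-type C9.

Step 16
Reactants: 21 C5 primary alcohol
Product: 22 C5 aldehyde (6R,7R,8R,10R)
Conditions: Dess–Martin periodinane, NaHCO3, CH2Cl2, 0 °C to rt
Reagents that add atoms: none
Why: Dess–Martin oxidation gives the aldehyde under buffered, non-basic conditions that should neither epimerise C6 nor oxidise the deactivated sulfur.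

Step 17
Reactants: 22 C5 aldehyde
Product: 23 (Z)-vinyl iodide (4Z,6R,7R,8R,10R)
Conditions: [Ph3PEt]I, n-BuLi, THF, 0 °C; I2, −78 °C; NaN(SiMe3)2, −78 to −20 °C; then 22, −78 °C
Reagents that add atoms: ethyltriphenylphosphonium iodide, CC[P+](c1ccccc1)(c1ccccc1)c1ccccc1.[I-]; iodine, II
Why: Stork–Zhao olefination, in which the α-iodo ylide should react with the aldehyde at −78 °C faster than with the conjugated lactone and give the (Z)-2-iodoalkene under kinetic control, which fixes the C4=C5 geometry and brings in C4 and C15.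

Step 18
Reactants: 23 (Z)-vinyl iodide
Product: 24 (Z)-vinylstannane, the cyclisation precursor (4Z,6R,7R,8R,10R)
Conditions: (Bu3Sn)2 (2 equiv), Pd(PPh3)4 (10 mol%), toluene, 80 °C
Reagents that add atoms: hexabutylditin, CCCC[Sn](CCCC)(CCCC)[Sn](CCCC)(CCCC)CCCC
Why: Palladium-catalysed iodine–tin exchange (oxidative addition, transmetalation from the distannane, reductive elimination) proceeds with retention of the Z geometry, and without a thiophilic copper salt the C3–S bond should stay untouched.

Step 19
Reactants: 24 (Z)-vinylstannane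
Product: 25 C8 triethylsilyl ether of the tricyclic core (4Z,6S,7R,8R,10R)
Conditions: Pd(PPh3)4 (20 mol%), Cu(O2CC4H3S) (copper thiophene-2-carboxylate, 2.5 equiv), degassed THF, 50 °C, syringe-pump addition of 24 to a final 1 mM
Reagents that add atoms: none
Why: Once monovalent copper has bound the sulfur, zerovalent palladium adds oxidatively into the C3–S bond of the vinylogous thioester, the carboxylate on copper takes up the tin while copper keeps the methanethiolate so that C4 passes to palladium, and reductive elimination forms C3–C4 with the alkene geometry unchanged. The closest known reaction type is the Liebeskind–Srogl variant of the Stille coupling of thioethers and vinylogous thioesters with vinylstannanes, run here in the manner of a Stille macrocyclisation. The ten-membered carbocycle is closed by joining the two chain ends, both sp2 carbons, through an eleven-membered palladacycle, and because reductive elimination is irreversible it can drive the strained oxygen-bridged dienone forward. No stereocentre is formed, and the neutral, base-free medium should leave C6, C7, C8, C10, the silyl ether and the methylene lactone as they are. The step needs ring closure to win over oligomerisation and the Z geometry to survive: the Z alkene, the trans-fused lactone and the quaternary C10 bend the chain so that C3 and C4 come close, slow addition keeps the stannane dilute, and vinyl transfer from tin is stereoretentive.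

**End game and side chain**

Step 20
Reactants: 25 C8 triethylsilyl ether of the tricyclic core
Product: 26 C8 alcohol of the tricyclic core (4Z,6S,7S,8R,10R)
Conditions: HF·pyridine, THF, 0 °C to rt
Reagents that add atoms: none
Why: Mildly acidic, fluoride-assisted cleavage of the secondary silyl ether should free the C8 hydroxyl group without harming the lactone, the dienone or any stereocentre.

Step 21
Reactants: 27 acetaldehyde, 28 tert-butyl acrylate
Product: 29 tert-butyl 3-hydroxy-2-methylidenebutanoate (racemic)
Conditions: DABCO (0.2 equiv), dioxane/H2O (1:1), rt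
Reagents that add atoms: none
Why: Morita–Baylis–Hillman reaction, whose racemic carbinol centre does not matter because it becomes sp2 in step 23.

Step 22
Reactants: 29 tert-butyl 3-hydroxy-2-methylidenebutanoate
Product: 30 tert-butyl 3-(acetyloxy)-2-methylidenebutanoate (racemic)
Conditions: Ac2O, pyridine, DMAP (cat.), CH2Cl2, 0 °C to rt
Reagents that add atoms: acetic anhydride, CC(=O)OC(C)=O
Why: Standard O-acylation of the secondary allylic alcohol.

Step 23
Reactants: 30 tert-butyl 3-(acetyloxy)-2-methylidenebutanoate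
Product: 31 tert-butyl (2E)-2-[(acetyloxy)methyl]but-2-enoate
Conditions: DABCO (0.2 equiv), THF, reflux
Reagents that add atoms: none
Why: Amine-catalysed allylic transposition (SN2' addition of DABCO, return of acetate at the primary carbon) under thermodynamic control should give the trisubstituted E enoate, in which the methyl group lies trans to the ester as in the target side chain.

Step 24
Reactants: 31 tert-butyl (2E)-2-[(acetyloxy)methyl]but-2-enoate
Product: 32 (2E)-2-[(acetyloxy)methyl]but-2-enoic acid
Conditions: CF3CO2H/CH2Cl2 (1:4), 0 °C to rt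
Reagents that add atoms: none
Why: Acidolysis of the tert-butyl ester through the tert-butyl cation leaves the primary acetate and the alkene geometry untouched.

Step 25
Reactants: 26 C8 alcohol of the tricyclic core, 32 (2E)-2-[(acetyloxy)methyl]but-2-enoic acid
Product: 33 target CNP0176571.1
Conditions: DCC, DMAP (0.2 equiv), CH2Cl2, 0 °C to rt
Reagents that add atoms: none
Why: Steglich esterification acylates the C8 hydroxyl group with retention because the C8–O bond is not broken, and the ionisable allylic acetate of the side chain is introduced only after all palladium steps.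

**Compound list**

1 | L-lactic acid, (S)-2-hydroxypropanoic acid | C[C@H](O)C(=O)O | starting material
2 | (2S,5S)-2-tert-butyl-5-methyl-1,3-dioxolan-4-one (cis) | C[C@@H]1O[C@H](C(C)(C)C)OC1=O | intermediate
3 | (2S,5R)-2-tert-butyl-5-methyl-5-(prop-2-en-1-yl)-1,3-dioxolan-4-one | C=CC[C@@]1(C)O[C@H](C(C)(C)C)OC1=O | intermediate
4 | (2R)-2-hydroxy-N-methoxy-N,2-dimethylpent-4-enamide | C=CC[C@@](C)(O)C(=O)N(C)OC | intermediate
5 | (3R)-3-hydroxy-3-methylhex-5-en-2-one | C=CC[C@@](C)(O)C(C)=O | intermediate
6 | (3R)-3-methyl-3-[(trimethylsilyl)oxy]hex-5-en-2-one | C=CC[C@@](C)(O[Si](C)(C)C)C(C)=O | intermediate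
7 | (4R)-4-methyl-1,1-bis(methylsulfanyl)-4-[(trimethylsilyl)oxy]hepta-1,6-dien-3-one | C=CC[C@@](C)(O[Si](C)(C)C)C(=O)C=C(SC)SC | intermediate
8 | (4R)-4-hydroxy-4-methyl-1,1-bis(methylsulfanyl)hepta-1,6-dien-3-one | C=CC[C@@](C)(O)C(=O)C=C(SC)SC | intermediate (not isolated)
9 | (2R)-2-methyl-5-(methylsulfanyl)-2-(prop-2-en-1-yl)furan-3(2H)-one | C=CC[C@@]1(C)OC(SC)=CC1=O | intermediate
10 | (2R)-2-(2,3-dihydroxypropyl)-2-methyl-5-(methylsulfanyl)furan-3(2H)-one (carbinol epimers) | OCC(O)C[C@@]1(C)OC(SC)=CC1=O | intermediate (not isolated)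
11 | 2-[(2R)-2-methyl-5-(methylsulfanyl)-3-oxo-2,3-dihydrofuran-2-yl]acetaldehyde | O=CC[C@@]1(C)OC(SC)=CC1=O | intermediate
12 | (S)-glyceraldehyde acetonide, (4S)-2,2-dimethyl-1,3-dioxolane-4-carbaldehyde | O=C[C@@H]1COC(C)(C)O1 | starting material
13 | methyl acrylate | C=CC(=O)OC | starting material
14 | methyl 2-{[(4S)-2,2-dimethyl-1,3-dioxolan-4-yl](hydroxy)methyl}prop-2-enoate (carbinol epimers) | C=C(C(=O)OC)C(O)[C@@H]1COC(C)(C)O1 | intermediate
15 | methyl (4S)-3,4,5-trihydroxy-2-methylidenepentanoate (C3 epimers) | C=C(C(=O)OC)C(O)[C@@H](O)CO | intermediate (not isolated)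
16 | (5S)-4-hydroxy-5-(hydroxymethyl)-3-methylideneoxolan-2-one (C4 epimers) | C=C1C(=O)O[C@@H](CO)C1O | intermediate
17 | (5S)-4-hydroxy-3-methylidene-5-{[(triethylsilyl)oxy]methyl}oxolan-2-one (C4 epimers) | C=C1C(=O)O[C@@H](CO[Si](CC)(CC)CC)C1O | intermediate
18 | (5R)-3-(bromomethyl)-5-{[(triethylsilyl)oxy]methyl}furan-2(5H)-one | BrCC1=C[C@H](CO[Si](CC)(CC)CC)OC1=O | intermediate
19 | (4S,5R)-4-{(1R)-1-hydroxy-2-[(2R)-2-methyl-5-(methylsulfanyl)-3-oxo-2,3-dihydrofuran-2-yl]ethyl}-3-methylidene-5-{[(triethylsilyl)oxy]methyl}oxolan-2-one (6R,7S,8R,10R) | C=C1C(=O)O[C@@H](CO[Si](CC)(CC)CC)[C@@H]1[C@H](O)C[C@@]2(C)OC(SC)=CC2=O | intermediate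
20 | (4R,5R)-4-{(1R)-2-[(2R)-2-methyl-5-(methylsulfanyl)-3-oxo-2,3-dihydrofuran-2-yl]-1-[(triethylsilyl)oxy]ethyl}-3-methylidene-5-{[(triethylsilyl)oxy]methyl}oxolan-2-one (6R,7R,8R,10R) | C=C1C(=O)O[C@@H](CO[Si](CC)(CC)CC)[C@@H]1[C@H](O[Si](CC)(CC)CC)C[C@@]2(C)OC(SC)=CC2=O | intermediate
21 | (4R,5R)-5-(hydroxymethyl)-4-{(1R)-2-[(2R)-2-methyl-5-(methylsulfanyl)-3-oxo-2,3-dihydrofuran-2-yl]-1-[(triethylsilyl)oxy]ethyl}-3-methylideneoxolan-2-one (6R,7R,8R,10R) | C=C1C(=O)O[C@@H](CO)[C@@H]1[C@H](O[Si](CC)(CC)CC)C[C@@]2(C)OC(SC)=CC2=O | intermediate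
22 | (2R,3R)-3-{(1R)-2-[(2R)-2-methyl-5-(methylsulfanyl)-3-oxo-2,3-dihydrofuran-2-yl]-1-[(triethylsilyl)oxy]ethyl}-4-methylidene-5-oxooxolane-2-carbaldehyde (6R,7R,8R,10R) | C=C1C(=O)O[C@@H](C=O)[C@@H]1[C@H](O[Si](CC)(CC)CC)C[C@@]2(C)OC(SC)=CC2=O | intermediate
23 | (4R,5R)-5-[(1Z)-2-iodoprop-1-en-1-yl]-4-{(1R)-2-[(2R)-2-methyl-5-(methylsulfanyl)-3-oxo-2,3-dihydrofuran-2-yl]-1-[(triethylsilyl)oxy]ethyl}-3-methylideneoxolan-2-one (4Z,6R,7R,8R,10R) | C=C1C(=O)O[C@@H](/C=C(/C)I)[C@@H]1[C@H](O[Si](CC)(CC)CC)C[C@@]2(C)OC(SC)=CC2=O | intermediate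
24 | (4R,5R)-4-{(1R)-2-[(2R)-2-methyl-5-(methylsulfanyl)-3-oxo-2,3-dihydrofuran-2-yl]-1-[(triethylsilyl)oxy]ethyl}-3-methylidene-5-[(1Z)-2-(tributylstannyl)prop-1-en-1-yl]oxolan-2-one (4Z,6R,7R,8R,10R) | C=C1C(=O)O[C@@H](/C=C(/C)[Sn](CCCC)(CCCC)CCCC)[C@@H]1[C@H](O[Si](CC)(CC)CC)C[C@@]2(C)OC(SC)=CC2=O | intermediate
25 | 1-oxo-8-[(triethylsilyl)oxy]-3,10-epoxygermacra-2,4,11(13)-trien-12,6-olide (4Z,6S,7R,8R,10R) | C=C1C(=O)O[C@H]2/C=C(/C)C3=CC(=O)[C@@](C)(C[C@@H](O[Si](CC)(CC)CC)[C@H]12)O3 | intermediate
26 | 8-hydroxy-1-oxo-3,10-epoxygermacra-2,4,11(13)-trien-12,6-olide (4Z,6S,7S,8R,10R) | C=C1C(=O)O[C@H]2/C=C(/C)C3=CC(=O)[C@@](C)(C[C@@H](O)[C@H]12)O3 | intermediate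
27 | acetaldehyde | CC=O | starting material
28 | tert-butyl acrylate | C=CC(=O)OC(C)(C)C | starting material
29 | tert-butyl 3-hydroxy-2-methylidenebutanoate (racemic) | C=C(C(C)O)C(=O)OC(C)(C)C | intermediate
30 | tert-butyl 3-(acetyloxy)-2-methylidenebutanoate (racemic) | C=C(C(C)OC(C)=O)C(=O)OC(C)(C)C | intermediate
31 | tert-butyl (2E)-2-[(acetyloxy)methyl]but-2-enoate | C/C=C(\COC(C)=O)C(=O)OC(C)(C)C | intermediate
32 | (2E)-2-[(acetyloxy)methyl]but-2-enoic acid | C/C=C(\COC(C)=O)C(=O)O | intermediate
33 | CNP0176571.1, the 8-O-[(2E)-2-(acetoxymethyl)but-2-enoyl] ester of 26 (4Z,6S,7S,8R,10R) | C=C1C(=O)O[C@H]2/C=C(/C)C3=CC(=O)[C@@](C)(C[C@@H](OC(=O)/C(=C/C)COC(C)=O)[C@H]12)O3 | target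

**Totals**

Total step count: 25. Longest linear sequence: 17 steps (steps 1–8, 13–20 and 25).

**Steps most likely to fail**

1. Step 19 (macrocyclisation). Intermolecular coupling to oligomers, protodestannylation or copper-induced homocoupling of the vinylstannane may outrun the strained ring closure. Fallback: setting out from aldehyde 22, Wittig methylenation ([Ph3PMe]Br, NaN(SiMe3)2, THF, −78 °C) would give the C6-vinyl lactone F1. Intermolecular coupling of its C3 methylsulfanyl group with tributyl(prop-1-en-2-yl)stannane under Pd(PPh3)4 and copper thiophene-2-carboxylate would give the 3-isopropenyl furanone F2, so that C3–C4 is made without strain. Ring-closing metathesis of F2 (second-generation Hoveyda–Grubbs catalyst, toluene, 80 °C, 1 mM) would then close the ten-membered ring at C4=C5 with loss of ethene and rejoin the route at 25; the oxygen-bridged bicycle should hold only the cis ring alkene.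

2. Step 17 (Stork–Zhao olefination). The basic ylide may epimerise C6 next to the aldehyde or add in conjugate fashion to the methylene lactone, and the Z selectivity may erode. Fallback: setting out from aldehyde 22, a base-free dibromo-olefination (CBr4, PPh3, CH2Cl2, 0 °C) would give the 1,1-dibromoalkene F3. Palladium-catalysed Negishi methylation (Me2Zn, PdCl2(DPEphos), THF), which replaces selectively the bromine trans to C6, would give the (Z)-2-bromoalkene F4; without copper the C3–S bond should stay intact. Tin exchange of F4 ((Bu3Sn)2, Pd(PPh3)4, toluene, 100 °C) would rejoin the route at 24.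

3. Step 13 (Barbier coupling). The furanone oxygen β to the aldehyde of 11 may be eliminated before the C–C bond forms, or the addition may be sluggish and lose its anti/trans preference through a mismatched influence of C10. Fallback: setting out from ketene dithioacetal 7, the same oxidative cleavage (K2OsO4·2H2O, NMO; NaIO4) would give the open-chain silyloxy aldehyde F5, whose C10 oxygen is a silyl ether and cannot leave. Indium coupling of F5 with 18 under the same chair control would give the adduct F6. CF3CO2H in wet CH2Cl2 would then remove both silyl groups and close the furanone to the diol F7, and Et3SiOTf (3 equiv) with 2,6-lutidine would rejoin the route at 20.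

**Further compounds**

F1 | step 19 | (4R,5S)-5-ethenyl-4-{(1R)-2-[(2R)-2-methyl-5-(methylsulfanyl)-3-oxo-2,3-dihydrofuran-2-yl]-1-[(triethylsilyl)oxy]ethyl}-3-methylideneoxolan-2-one | C=C1C(=O)O[C@@H](C=C)[C@@H]1[C@H](O[Si](CC)(CC)CC)C[C@@]2(C)OC(SC)=CC2=O
F2 | step 19 | (4R,5S)-5-ethenyl-4-{(1R)-2-[(2R)-2-methyl-3-oxo-5-(prop-1-en-2-yl)-2,3-dihydrofuran-2-yl]-1-[(triethylsilyl)oxy]ethyl}-3-methylideneoxolan-2-one | C=C1C(=O)O[C@@H](C=C)[C@@H]1[C@H](O[Si](CC)(CC)CC)C[C@@]2(C)OC(C(C)=C)=CC2=O
F3 | step 17 | (4R,5R)-5-(2,2-dibromoethenyl)-4-{(1R)-2-[(2R)-2-methyl-5-(methylsulfanyl)-3-oxo-2,3-dihydrofuran-2-yl]-1-[(triethylsilyl)oxy]ethyl}-3-methylideneoxolan-2-one | C=C1C(=O)O[C@@H](C=C(Br)Br)[C@@H]1[C@H](O[Si](CC)(CC)CC)C[C@@]2(C)OC(SC)=CC2=O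
F4 | step 17 | (4R,5R)-5-[(1Z)-2-bromoprop-1-en-1-yl]-4-{(1R)-2-[(2R)-2-methyl-5-(methylsulfanyl)-3-oxo-2,3-dihydrofuran-2-yl]-1-[(triethylsilyl)oxy]ethyl}-3-methylideneoxolan-2-one | C=C1C(=O)O[C@@H](/C=C(/C)Br)[C@@H]1[C@H](O[Si](CC)(CC)CC)C[C@@]2(C)OC(SC)=CC2=O
F5 | step 13 | (3R)-3-methyl-6,6-bis(methylsulfanyl)-4-oxo-3-[(trimethylsilyl)oxy]hex-5-enal | O=CC[C@@](C)(O[Si](C)(C)C)C(=O)C=C(SC)SC
F6 | step 13 | (4S,5R)-4-{(1R,3R)-1-hydroxy-3-methyl-6,6-bis(methylsulfanyl)-4-oxo-3-[(trimethylsilyl)oxy]hex-5-en-1-yl}-3-methylidene-5-{[(triethylsilyl)oxy]methyl}oxolan-2-one | C=C1C(=O)O[C@@H](CO[Si](CC)(CC)CC)[C@@H]1[C@H](O)C[C@@](C)(O[Si](C)(C)C)C(=O)C=C(SC)SC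
F7 | step 13 | (4S,5R)-4-{(1R)-1-hydroxy-2-[(2R)-2-methyl-5-(methylsulfanyl)-3-oxo-2,3-dihydrofuran-2-yl]ethyl}-5-(hydroxymethyl)-3-methylideneoxolan-2-one | C=C1C(=O)O[C@@H](CO)[C@@H]1[C@H](O)C[C@@]2(C)OC(SC)=CC2=O
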